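**Retrosynthetic overview**
1. Target ⇐ free triol (Mitsunobu esterification of the primary allylic alcohol with angelic acid) ⇐ Eschenmoser methylenation of the saturated cis-fused lactone.
2. Key disconnection: the C3a'–C6a' bond of the lactone bicycle. An NHC-generated homoenolate (β-carbon of an enal arm) adds to an aldehyde arm on the same quaternary carbon; this single step closes the cyclopentane and the γ-lactone.
3. Spiro carbon: allyl first (ends cis to the ring methyl, later the enal arm), then prenyl (enters trans to the methyl, later the aldehyde arm), on the α'-carbon of (S)-5-methylcyclohex-2-enone.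
4. Cyclohexene oxygens: alkoxymethyl-lithium addition with oxidative 1,3-carbonyl transposition, α'-hydroxylation trans to the methyl, Luche reduction to the trans-diol.
5. Ring order: cyclohexenone first (organocatalytic Michael/aldol), then cyclopentane and lactone together in the key step.

Assumption: the sense of induction of the two chiral catalysts (steps 1 and 9) is taken from the usual shielding models and the substrate bias argued in step 9; the mirror-image catalyst would be used, with no other change, if an experiment showed the opposite sense.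

Numbering used in spiro names: cyclohexene C1 (spiro), C2 (bears CH2O), C3 (=CH), C4, C5, C6 (CHMe); lactone bicycle O1', C2' (C=O), C3', C3a', C4', C5' (spiro), C6', C6a'.

**Step 1**
Reactants: 1 (2E)-but-2-enal; 2 tert-butyl 3-oxobutanoate
Product: 5 (5S)-5-methylcyclohex-2-en-1-one, via Michael adduct 3 (not isolated), via cyclic keto ester 4 (not isolated)
Conditions: (R)-2-{bis[3,5-bis(trifluoromethyl)phenyl](trimethylsilyloxy)methyl}pyrrolidine (10 mol%), neat, 20 °C; then p-TsOH·H2O (20 mol%), toluene, 80 °C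
Reagents that add atoms: none
Why: Iminium-catalysed asymmetric Michael addition of the keto ester to the enal (the diarylprolinol silyl ether shields one face of the β-carbon and so sets the methyl-bearing stereocentre), followed in the same pot by acid-promoted intramolecular aldol condensation, tert-butyl ester cleavage and decarboxylation.

**Step 2**
Reactants: 5 (5S)-5-methylcyclohex-2-en-1-one; 6 3-bromoprop-1-ene
Product: 8 (5S,6R)-5-methyl-6-(prop-2-en-1-yl)cyclohex-2-en-1-one, via lithium dienolate 7 (not isolated)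
Conditions: LiN(iPr)2, THF, −78 °C; then 6, −78 → 0 °C
Reagents that add atoms: none
Why: Kinetic α'-deprotonation of the enone gives the cross-conjugated dienolate, which is allylated (SN2) trans to the neighbouring methyl; this centre is re-enolised in step 3, so its configuration is not critical.

**Step 3**
Reactants: 8 (5S,6R)-5-methyl-6-(prop-2-en-1-yl)cyclohex-2-en-1-one; 9 1-bromo-3-methylbut-2-ene
Product: 11 (5S,6R)-5-methyl-6-(3-methylbut-2-en-1-yl)-6-(prop-2-en-1-yl)cyclohex-2-en-1-one, via lithium dienolate 10 (not isolated)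
Conditions: LiN(iPr)2, THF/DMPU, −78 °C; then 9, −78 → −20 °C
Reagents that add atoms: none
Why: Second α'-enolate alkylation: in the tetrasubstituted enolate the C5 methyl sits pseudoaxial to avoid allylic strain with the C6 allyl group, so prenyl bromide attacks the opposite face and the quaternary (future spiro) centre forms with prenyl trans and allyl cis to the methyl.

**Step 4**
Reactants: 11 (5S,6R)-5-methyl-6-(3-methylbut-2-en-1-yl)-6-(prop-2-en-1-yl)cyclohex-2-en-1-one; 12 tributyl[(methoxymethoxy)methyl]stannane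
Product: 13 (5S,6R)-1-[(methoxymethoxy)methyl]-5-methyl-6-(3-methylbut-2-en-1-yl)-6-(prop-2-en-1-yl)cyclohex-2-en-1-ol (C1 epimers)
Conditions: 12, n-BuLi, THF, −78 °C; then 11, −78 °C; H2O
Reagents that add atoms: none
Why: Tin–lithium exchange gives the α-alkoxy organolithium (a hydroxymethyl anion equivalent), which adds 1,2 to the enone carbonyl; the new carbinol centre is removed in step 5, so both epimers are used.

**Step 5**
Reactants: 13 (5S,6R)-1-[(methoxymethoxy)methyl]-5-methyl-6-(3-methylbut-2-en-1-yl)-6-(prop-2-en-1-yl)cyclohex-2-en-1-ol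
Product: 14 (4R,5S)-3-[(methoxymethoxy)methyl]-5-methyl-4-(3-methylbut-2-en-1-yl)-4-(prop-2-en-1-yl)cyclohex-2-en-1-one
Conditions: pyridinium chlorochromate (C5H5NH)[CrO3Cl], 4 Å MS, CH2Cl2, 23 °C
Reagents that add atoms: pyridinium chlorochromate, [O-][Cr](=O)(=O)Cl.c1cc[nH+]cc1 (an oxo oxygen of chromium becomes the new carbonyl oxygen)
Why: Babler–Dauben oxidative transposition: the tertiary allylic chromate ester undergoes a [3,3] shift and the transposed secondary chromate is oxidised, giving the β-substituted enone and relieving strain next to the quaternary carbon.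

**Step 6**
Reactants: 14 (4R,5S)-3-[(methoxymethoxy)methyl]-5-methyl-4-(3-methylbut-2-en-1-yl)-4-(prop-2-en-1-yl)cyclohex-2-en-1-one
Product: 17 (4R,5R,6S)-6-(methoxymethoxy)-3-[(methoxymethoxy)methyl]-5-methyl-4-(3-methylbut-2-en-1-yl)-4-(prop-2-en-1-yl)cyclohex-2-en-1-one, via potassium dienolate 15 (not isolated), via potassium alkoxide 16 (not isolated)
Conditions: KN(SiMe3)2, THF, −78 °C; 2-(phenylsulfonyl)-3-phenyloxaziridine, −78 °C; then MOMCl, −78 → 0 °C
Reagents that add atoms: 2-(phenylsulfonyl)-3-phenyloxaziridine, O=S(=O)(c1ccccc1)N1OC1c1ccccc1; chloromethyl methyl ether, COCCl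
Why: Davis α'-hydroxylation of the kinetic enolate, with oxygen delivered anti to the adjacent methyl (as in carvone-type enolates) to set the trans relationship, and the alkoxide trapped as its MOM ether (Williamson) so that the periodate step cannot cleave an acyloin.

**Step 7**
Reactants: 17 (4R,5R,6S)-6-(methoxymethoxy)-3-[(methoxymethoxy)methyl]-5-methyl-4-(3-methylbut-2-en-1-yl)-4-(prop-2-en-1-yl)cyclohex-2-en-1-one
Product: 19 [(1R,5S,6R)-5-(methoxymethoxy)-2-[(methoxymethoxy)methyl]-6-methyl-4-oxo-1-(prop-2-en-1-yl)cyclohex-2-en-1-yl]acetaldehyde, via prenyl epoxide 18 (not isolated)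
Conditions: mCPBA, NaHCO3, CH2Cl2, 0 °C; then H5IO6, THF/H2O, 0 °C
Reagents that add atoms: mCPBA, OOC(=O)c1cccc(Cl)c1
Why: Prilezhaev epoxidation is far faster at the electron-rich trisubstituted prenyl alkene than at the monosubstituted allyl group or the electron-poor enone, and periodic acid then opens and cleaves the epoxide to the aldehyde and acetone.

**Step 8**
Reactants: 19 [(1R,5S,6R)-5-(methoxymethoxy)-2-[(methoxymethoxy)methyl]-6-methyl-4-oxo-1-(prop-2-en-1-yl)cyclohex-2-en-1-yl]acetaldehyde; 1 (2E)-but-2-enal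
Product: 20 (2E)-4-[(1R,5S,6R)-5-(methoxymethoxy)-2-[(methoxymethoxy)methyl]-6-methyl-4-oxo-1-(2-oxoethyl)cyclohex-2-en-1-yl]but-2-enal
Conditions: 1 (5 equiv), second-generation Hoveyda–Grubbs catalyst RuCl2(H2IMes)(=CH-C6H4-2-OiPr) (5 mol%), CH2Cl2, 40 °C
Reagents that add atoms: none
Why: Olefin cross-metathesis of the only terminal alkene with excess crotonaldehyde gives the E-enal; it is done after the prenyl group is gone so that no ring-closing metathesis of two geminal alkenyl arms can compete, and the trisubstituted ring enone is inert.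

**Step 9**
Reactants: 20 (2E)-4-[(1R,5S,6R)-5-(methoxymethoxy)-2-[(methoxymethoxy)methyl]-6-methyl-4-oxo-1-(2-oxoethyl)cyclohex-2-en-1-yl]but-2-enal
Product: 21 (1R,3a'R,5S,6R,6a'R)-5-(methoxymethoxy)-2-[(methoxymethoxy)methyl]-6-methylhexahydrospiro[cyclohex-2-ene-1,5'-cyclopenta[b]furan]-2',4-dione
Conditions: (5aS,10bR)-2-mesityl-5a,10b-dihydro-4H,6H-indeno[2,1-b][1,2,4]triazolo[4,3-d][1,4]oxazin-2-ium chloride (10 mol%), DBU (15 mol%), THF (0.02 M), 25 °C
Reagents that add atoms: none
Why: Proposed new method: the carbene adds to the enal and the resulting Breslow intermediate reacts as a homoenolate, so the normally electrophilic β-carbon attacks the tethered aldehyde carbon (5-exo) and the new alkoxide is acylated by the acyl azolium, which is only possible cis and releases the catalyst; the enal arm is the one cis to the C6 methyl, so its azolium-bearing substituent turns away from that methyl toward the face of the ring alkene carbon C2, a bias the chiral catalyst is chosen to reinforce, and the closest known reactions are the NHC-catalysed enal–aldehyde γ-butyrolactone annulation and its intramolecular enal–ketone variants.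

**Step 10**
Reactants: 21 (1R,3a'R,5S,6R,6a'R)-5-(methoxymethoxy)-2-[(methoxymethoxy)methyl]-6-methylhexahydrospiro[cyclohex-2-ene-1,5'-cyclopenta[b]furan]-2',4-dione
Product: 22 (1R,3a'R,4S,5S,6R,6a'R)-4-hydroxy-5-(methoxymethoxy)-2-[(methoxymethoxy)methyl]-6-methylhexahydrospiro[cyclohex-2-ene-1,5'-cyclopenta[b]furan]-2'-one
Conditions: NaBH4, CeCl3·7H2O, MeOH, −78 → −40 °C
Reagents that add atoms: none
Why: Luche 1,2-reduction of the enone: axial hydride delivery (no 1,3-diaxial substituent on that face) gives the equatorial allylic alcohol trans to the neighbouring OMOM group, and the lactone is untouched.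

**Step 11**
Reactants: 22 (1R,3a'R,4S,5S,6R,6a'R)-4-hydroxy-5-(methoxymethoxy)-2-[(methoxymethoxy)methyl]-6-methylhexahydrospiro[cyclohex-2-ene-1,5'-cyclopenta[b]furan]-2'-one
Product: 26 (1R,3a'R,4S,5S,6R,6a'R)-4-hydroxy-5-(methoxymethoxy)-2-[(methoxymethoxy)methyl]-6-methyl-3'-methylidenehexahydrospiro[cyclohex-2-ene-1,5'-cyclopenta[b]furan]-2'-one, via dilithio enolate 23 (not isolated), via Mannich base 24 (not isolated), via ammonium iodide 25 (not isolated)
Conditions: LiN(iPr)2 (2.3 equiv), THF, −78 °C; CH2=NMe2+ I−, −78 → 0 °C; aqueous work-up; MeI, MeOH, 23 °C; then NaHCO3 (aq), CH2Cl2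
Reagents that add atoms: N,N-dimethylmethyleneiminium iodide (Eschenmoser's salt), C=[N+](C)C.[I-]
Why: Eschenmoser methylenation: the lactone enolate (the free alcohol is carried as its lithium alkoxide) undergoes a Mannich reaction, and quaternisation followed by mild-base elimination of trimethylamine gives the exocyclic enoate without touching the ring-fusion centres.

**Step 12**
Reactants: 26 (1R,3a'R,4S,5S,6R,6a'R)-4-hydroxy-5-(methoxymethoxy)-2-[(methoxymethoxy)methyl]-6-methyl-3'-methylidenehexahydrospiro[cyclohex-2-ene-1,5'-cyclopenta[b]furan]-2'-one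
Product: 27 (1R,3a'R,4S,5S,6R,6a'R)-4,5-dihydroxy-2-(hydroxymethyl)-6-methyl-3'-methylidenehexahydrospiro[cyclohex-2-ene-1,5'-cyclopenta[b]furan]-2'-one
Conditions: HCl (1.25 M in MeOH), 0 → 23 °C
Reagents that add atoms: none
Why: Acid-catalysed acetal exchange with methanol removes both MOM groups as dimethoxymethane; the α-methylene lactone is stable to acid and the trans-diol cannot close a strain-free methylene acetal.

**Step 13**
Reactants: 27 (1R,3a'R,4S,5S,6R,6a'R)-4,5-dihydroxy-2-(hydroxymethyl)-6-methyl-3'-methylidenehexahydrospiro[cyclohex-2-ene-1,5'-cyclopenta[b]furan]-2'-one; 28 (2Z)-2-methylbut-2-enoic acid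
Product: 29 [(1R,3a'R,4S,5S,6R,6a'R)-4,5-dihydroxy-6-methyl-3'-methylidene-2'-oxohexahydrospiro[cyclohex-2-ene-1,5'-cyclopenta[b]furan]-2-yl]methyl (2Z)-2-methylbut-2-enoate
Conditions: 28 (1.1 equiv), PPh3, DIAD, THF, 0 °C
Reagents that add atoms: none
Why: Mitsunobu esterification: the unhindered primary allylic alcohol is activated much faster than the two secondary alcohols, and carboxylate SN2 displacement under these neutral conditions keeps the Z geometry of the angelate.

**Compound list**
1 | (2E)-but-2-enal | C/C=C/C=O | starting material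
2 | tert-butyl 3-oxobutanoate | CC(=O)CC(=O)OC(C)(C)C | starting material
3 | tert-butyl (3S)-2-acetyl-3-methyl-5-oxopentanoate (C2 epimers) | O=CC[C@H](C)C(C(C)=O)C(=O)OC(C)(C)C | intermediate (not isolated)
4 | tert-butyl (6S)-6-methyl-2-oxocyclohex-3-ene-1-carboxylate (C1 epimers) | O=C1C=CC[C@H](C)C1C(=O)OC(C)(C)C | intermediate (not isolated)
5 | (5S)-5-methylcyclohex-2-en-1-one | O=C1C=CC[C@H](C)C1 | intermediate
6 | 3-bromoprop-1-ene | C=CCBr | starting material
7 | lithium (3S)-3-methylcyclohexa-1,5-dien-1-olate | [Li]OC1=C[C@@H](C)CC=C1 | intermediate (not isolated)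
8 | (5S,6R)-5-methyl-6-(prop-2-en-1-yl)cyclohex-2-en-1-one | O=C1C=CC[C@H](C)[C@H]1CC=C | intermediate
9 | 1-bromo-3-methylbut-2-ene | CC(C)=CCBr | starting material
10 | lithium (3S)-3-methyl-2-(prop-2-en-1-yl)cyclohexa-1,5-dien-1-olate | [Li]OC1=C(CC=C)[C@@H](C)CC=C1 | intermediate (not isolated)
11 | (5S,6R)-5-methyl-6-(3-methylbut-2-en-1-yl)-6-(prop-2-en-1-yl)cyclohex-2-en-1-one | CC(C)=CC[C@@]1(CC=C)C(=O)C=CC[C@@H]1C | intermediate
12 | tributyl[(methoxymethoxy)methyl]stannane | CCCC[Sn](CCCC)(CCCC)COCOC | starting material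
13 | (5S,6R)-1-[(methoxymethoxy)methyl]-5-methyl-6-(3-methylbut-2-en-1-yl)-6-(prop-2-en-1-yl)cyclohex-2-en-1-ol (C1 epimers) | CC(C)=CC[C@@]1(CC=C)C(O)(COCOC)C=CC[C@@H]1C | intermediate
14 | (4R,5S)-3-[(methoxymethoxy)methyl]-5-methyl-4-(3-methylbut-2-en-1-yl)-4-(prop-2-en-1-yl)cyclohex-2-en-1-one | CC(C)=CC[C@@]1(CC=C)C(COCOC)=CC(=O)C[C@@H]1C | intermediate
15 | potassium (3S,4R)-5-[(methoxymethoxy)methyl]-3-methyl-4-(3-methylbut-2-en-1-yl)-4-(prop-2-en-1-yl)cyclohexa-1,5-dien-1-olate | CC(C)=CC[C@@]1(CC=C)C(COCOC)=CC([O-])=C[C@@H]1C.[K+] | intermediate (not isolated)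
16 | potassium (1S,5R,6R)-4-[(methoxymethoxy)methyl]-6-methyl-5-(3-methylbut-2-en-1-yl)-2-oxo-5-(prop-2-en-1-yl)cyclohex-3-en-1-olate | CC(C)=CC[C@@]1(CC=C)C(COCOC)=CC(=O)[C@@H]([O-])[C@@H]1C.[K+] | intermediate (not isolated)
17 | (4R,5R,6S)-6-(methoxymethoxy)-3-[(methoxymethoxy)methyl]-5-methyl-4-(3-methylbut-2-en-1-yl)-4-(prop-2-en-1-yl)cyclohex-2-en-1-one | CC(C)=CC[C@@]1(CC=C)C(COCOC)=CC(=O)[C@@H](OCOC)[C@@H]1C | intermediate
18 | (4R,5R,6S)-4-[(3,3-dimethyloxiran-2-yl)methyl]-6-(methoxymethoxy)-3-[(methoxymethoxy)methyl]-5-methyl-4-(prop-2-en-1-yl)cyclohex-2-en-1-one (oxirane epimers) | CC1(C)OC1C[C@@]2(CC=C)C(COCOC)=CC(=O)[C@@H](OCOC)[C@@H]2C | intermediate (not isolated)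
19 | [(1R,5S,6R)-5-(methoxymethoxy)-2-[(methoxymethoxy)methyl]-6-methyl-4-oxo-1-(prop-2-en-1-yl)cyclohex-2-en-1-yl]acetaldehyde | O=CC[C@@]1(CC=C)C(COCOC)=CC(=O)[C@@H](OCOC)[C@@H]1C | intermediate
20 | (2E)-4-[(1R,5S,6R)-5-(methoxymethoxy)-2-[(methoxymethoxy)methyl]-6-methyl-4-oxo-1-(2-oxoethyl)cyclohex-2-en-1-yl]but-2-enal | O=CC[C@@]1(C/C=C/C=O)C(COCOC)=CC(=O)[C@@H](OCOC)[C@@H]1C | intermediate
21 | (1R,3a'R,5S,6R,6a'R)-5-(methoxymethoxy)-2-[(methoxymethoxy)methyl]-6-methylhexahydrospiro[cyclohex-2-ene-1,5'-cyclopenta[b]furan]-2',4-dione (cis-fused lactone) | C1C(=O)O[C@@H]2C[C@@]3(C[C@H]12)C(COCOC)=CC(=O)[C@@H](OCOC)[C@@H]3C | intermediate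
22 | (1R,3a'R,4S,5S,6R,6a'R)-4-hydroxy-5-(methoxymethoxy)-2-[(methoxymethoxy)methyl]-6-methylhexahydrospiro[cyclohex-2-ene-1,5'-cyclopenta[b]furan]-2'-one | C1C(=O)O[C@@H]2C[C@@]3(C[C@H]12)C(COCOC)=C[C@H](O)[C@@H](OCOC)[C@@H]3C | intermediate
23 | dilithium salt of 22 (C4 alkoxide and lactone enolate) | C1=C(O[Li])O[C@@H]2C[C@@]3(C[C@H]12)C(COCOC)=C[C@H](O[Li])[C@@H](OCOC)[C@@H]3C | intermediate (not isolated)
24 | (1R,3a'R,4S,5S,6R,6a'R)-3'-[(dimethylamino)methyl]-4-hydroxy-5-(methoxymethoxy)-2-[(methoxymethoxy)methyl]-6-methylhexahydrospiro[cyclohex-2-ene-1,5'-cyclopenta[b]furan]-2'-one (C3' epimers) | CN(C)CC1C(=O)O[C@@H]2C[C@@]3(C[C@H]12)C(COCOC)=C[C@H](O)[C@@H](OCOC)[C@@H]3C | intermediate (not isolated)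
25 | N,N,N-trimethylammonium iodide of 24 (methiodide of the Mannich base) | C[N+](C)(C)CC1C(=O)O[C@@H]2C[C@@]3(C[C@H]12)C(COCOC)=C[C@H](O)[C@@H](OCOC)[C@@H]3C.[I-] | intermediate (not isolated)
26 | (1R,3a'R,4S,5S,6R,6a'R)-4-hydroxy-5-(methoxymethoxy)-2-[(methoxymethoxy)methyl]-6-methyl-3'-methylidenehexahydrospiro[cyclohex-2-ene-1,5'-cyclopenta[b]furan]-2'-one | C=C1C(=O)O[C@@H]2C[C@@]3(C[C@H]12)C(COCOC)=C[C@H](O)[C@@H](OCOC)[C@@H]3C | intermediate
27 | (1R,3a'R,4S,5S,6R,6a'R)-4,5-dihydroxy-2-(hydroxymethyl)-6-methyl-3'-methylidenehexahydrospiro[cyclohex-2-ene-1,5'-cyclopenta[b]furan]-2'-one | C=C1C(=O)O[C@@H]2C[C@@]3(C[C@H]12)C(CO)=C[C@H](O)[C@@H](O)[C@@H]3C | intermediate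
28 | (2Z)-2-methylbut-2-enoic acid (angelic acid) | C/C=C(/C)C(=O)O | starting material
29 | [(1R,3a'R,4S,5S,6R,6a'R)-4,5-dihydroxy-6-methyl-3'-methylidene-2'-oxohexahydrospiro[cyclohex-2-ene-1,5'-cyclopenta[b]furan]-2-yl]methyl (2Z)-2-methylbut-2-enoate (CNP0224912.1) | C=C1C(=O)O[C@@H]2C[C@@]3(C[C@H]12)C(COC(=O)/C(C)=C\C)=C[C@H](O)[C@@H](O)[C@@H]3C | target

**Totals**
Total step count: 13. Longest linear sequence: 13 steps (1 and 2 to 29; all other building blocks are commercial).

**Three steps most likely to fail**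

Step 9. The carbene may instead turn the aliphatic aldehyde into an acyl anion (Stetter or benzoin products), and the facial selectivity rests on a remote 1,3-relationship to the spiro centre. The fallback makes the same bond with an acyl anion instead of a homoenolate. It sets out from 19. Cross-metathesis with methyl acrylate (same ruthenium catalyst) gives methyl (2E)-4-[(1R,5S,6R)-5-(methoxymethoxy)-2-[(methoxymethoxy)methyl]-6-methyl-4-oxo-1-(2-oxoethyl)cyclohex-2-en-1-yl]but-2-enoate F1. An intramolecular Stetter reaction (aminoindanol-derived N-pentafluorophenyl triazolium tetrafluoroborate, KN(SiMe3)2 cat., toluene) closes the cyclopentanone and sets C3a', giving methyl [(2R,5R,9S,10R)-9-(methoxymethoxy)-6-[(methoxymethoxy)methyl]-10-methyl-3,8-dioxospiro[4.5]dec-6-en-2-yl]acetate F2. LiBH(s-Bu)3 in THF at −78 °C reduces only the unhindered cyclopentanone, from the face opposite the side chain, and the cis alkoxide lactonises onto the methyl ester. This comes back to the route at 21.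

Step 3. Deprotonation of 8 at its hindered tertiary α'-carbon can lose out to γ-deprotonation or O-alkylation, and the spiro configuration depends on the face selectivity of this one alkylation. The fallback builds the quaternary carbon by decarboxylative allylation and sets out from 5. C-acylation (LiN(iPr)2; 3-methylbut-2-en-1-yl 1H-imidazole-1-carboxylate, BF3·OEt2, THF, −78 °C) gives 3-methylbut-2-en-1-yl (6S)-6-methyl-2-oxocyclohex-3-ene-1-carboxylate F3. K2CO3 and 6 in acetone give 3-methylbut-2-en-1-yl (1S,6S)-6-methyl-2-oxo-1-(prop-2-en-1-yl)cyclohex-3-ene-1-carboxylate F4. Pd(PPh3)4 in THF then triggers Tsuji decarboxylative prenylation, the prenyl group joining the enolate carbon at its unsubstituted terminus and on the face away from the methyl group. This comes back to the route at 11; compound 8 is bypassed.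

Step 13. The triol offers three hydroxyl groups, and any base-mediated acylation variant risks angelate-to-tiglate isomerisation. The fallback separates the site selection from the ester formation and sets out from 27. MsCl, 2,4,6-collidine and LiCl in DMF at 0 °C convert only the primary allylic alcohol into (1R,3a'R,4S,5S,6R,6a'R)-2-(chloromethyl)-4,5-dihydroxy-6-methyl-3'-methylidenehexahydrospiro[cyclohex-2-ene-1,5'-cyclopenta[b]furan]-2'-one F5. Displacement with the caesium salt of 28 (Cs2CO3, DMF, 20 °C) comes back to the route at 29.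

**Further compounds**
F1 | step 9 | methyl (2E)-4-[(1R,5S,6R)-5-(methoxymethoxy)-2-[(methoxymethoxy)methyl]-6-methyl-4-oxo-1-(2-oxoethyl)cyclohex-2-en-1-yl]but-2-enoate | O=CC[C@@]1(C/C=C/C(=O)OC)C(COCOC)=CC(=O)[C@@H](OCOC)[C@@H]1C
F2 | step 9 | methyl [(2R,5R,9S,10R)-9-(methoxymethoxy)-6-[(methoxymethoxy)methyl]-10-methyl-3,8-dioxospiro[4.5]dec-6-en-2-yl]acetate | COC(=O)C[C@H]1C[C@]2(CC1=O)C(COCOC)=CC(=O)[C@@H](OCOC)[C@@H]2C
F3 | step 3 | 3-methylbut-2-en-1-yl (6S)-6-methyl-2-oxocyclohex-3-ene-1-carboxylate (C1 epimers) | CC(C)=CCOC(=O)C1C(=O)C=CC[C@@H]1C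
F4 | step 3 | 3-methylbut-2-en-1-yl (1S,6S)-6-methyl-2-oxo-1-(prop-2-en-1-yl)cyclohex-3-ene-1-carboxylate | CC(C)=CCOC(=O)[C@]1(CC=C)C(=O)C=CC[C@@H]1C
F5 | step 13 | (1R,3a'R,4S,5S,6R,6a'R)-2-(chloromethyl)-4,5-dihydroxy-6-methyl-3'-methylidenehexahydrospiro[cyclohex-2-ene-1,5'-cyclopenta[b]furan]-2'-one | C=C1C(=O)O[C@@H]2C[C@@]3(C[C@H]12)C(CCl)=C[C@H](O)[C@@H](O)[C@@H]3C
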